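## Structural features

The target is a 1,4-benzodioxane neolignan: benzene ring B is fused to a six-membered dioxane whose two sp3 carbons are C7, carrying ring A (3,4-dihydroxy-5-methoxyphenyl), and C8, carrying the hydroxymethyl carbon C9 (lignan labels; O7 and O8 are the ring B oxygens bonded to C7 and C8). Ring B is unsymmetrical: the carbon bearing O8 has a methoxy neighbour and lies para to the (E)-propenal chain, whereas the carbon bearing O7 has an aromatic C–H neighbour and lies meta to the chain, so ring A must end up on the O7 side. C7 and C8 are adjacent stereocentres, both R, with aryl and hydroxymethyl trans on the dioxane. The fragile groups are the ring A catechol (oxidation, base), the enal (nucleophiles, hydride, over-olefination) and the C7–O7 bond, which is a para-hydroxybenzyl aryl ether and ionises easily. That lability allows C7 to be left to thermodynamic control (trans), so the real difficulty is the absolute configuration at C8 together with the O7/O8 regiochemistry. The key step uses the fact that C8 is bonded to O8 directly and to O7 through C7 alone: C8 with both oxygens is a catechol acetal (a 1,3-benzodioxole), and the dioxane is that five-membered ring with one more carbon, C7 bearing ring A, inserted into the O7–C8 bond as an aryl carbene.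

## Logic of the disconnections

**17 to 16.** The three O–Si bonds (two on ring A, one at C9) are cut. The free catechol and primary alcohol would not survive hydride, MnO2, the ylide or the carbene, and silyl ethers can be removed together at the end. Nothing is gained in skeleton. The forward step must spare the enal and should let C7 settle trans by reversible C7–O7 ionisation without touching C8.

**16 to 15.** The Cα=Cβ double bond of the enal is cut, the two carbons returning to a formyl-stabilised phosphorus ylide. This removes the only alkene from all earlier intermediates, which matters because an alkene would be cyclopropanated by the carbene. The forward step must be E-selective and stop after one homologation.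

**15 to 13 through 14.** No skeletal bond is cut; the formyl C–H of 15 is traded back, via the benzylic C–OH of 14, for the ester C–OMe of 13. An ester is inert to the carbene, deactivates ring B toward cyclopropanation and, being para to O8, lowers the basicity of O8 relative to O7. The forward steps must reduce and reoxidise without loss of aryl or alkyl silyl ethers.

**13 to 6 and 12 (12 from 11, 11 from 10).** The bonds O7–C7 and C7–C8 are cut. C7 becomes a carbene carbon, stored as the diazo group of 12, and C8 returns to O7 to give the five-membered acetal of 6. The heterocycle and its oxygen regiochemistry reduce to a catechol acetal, the two halves are joined convergently, and the stereochemical problem shrinks to one acetal carbon. The forward step must form the ylide at O7 and not at O8, shift C8 with retention, and let a weakly basic aryl acetal oxygen compete with carbene dimerisation. For this reason the ring A oxygens of 10 are silylated and not protected as alkoxymethyl acetals: an alkyl acetal oxygen would be a better carbene acceptor than O7 and carries its own migrating carbon, while aryl silyl ether oxygens are hindered and barely basic.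

**6 to 4 through 5.** The C9 O–Si bond is cut, and then the enantiomers of 4 are separated. The acetal carbon is stereogenic only because ring B is unsymmetrical, so no asymmetric acetalisation is available; resolution is placed on a small, cheap, early intermediate. The forward step needs an enzyme that senses substituents remote from the carbinol.

**4 to 1 and 2 through 3.** The oxidation level of C9 is raised to the ester of 3, and then both acetal bonds O7–C8 and O8–C8 are cut to a catechol and a geminal dibromide. This reaches two commercial compounds. The forward reduction must distinguish the acetal-bound ester from the aryl ester.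

**10 to 8 and 9; 8 to 7.** The C=N bond is cut, then the two aryl O–Si bonds, reaching commercial 7 and 9. The forward steps are routine.

## Other disconnections considered

**Alternative 1:** Oxetane A1 is cut through C7–C8 and O–C9, back to ring A aldehyde A2 and ring B aryl vinyl ether A3, in which O8 is already bonded to C8. The dioxane forms only afterwards, when freed O7 displaces the oxetane oxygen at C7.
- Forward key step: irradiation of A2 with A3 (Paternò–Büchi reaction). The triplet carbonyl oxygen adds to terminal C9 and the 1,4-biradical closes C7–C8.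
- In its favour: both partners are a few steps from commercial phenols. O8–C8 exists before any ring is made, so the O7/O8 question never arises; on regiochemistry this plan is better than the chosen one. The later closure is driven by oxetane strain and tolerates either C7 configuration, the same tolerance the chosen plan has (equal). The step count, roughly eight, would be lower than eleven (better).
- Against it here: nothing in A2 or A3 controls the absolute configuration at C8, so A1 would be racemic at the one centre that cannot be repaired later. A resolution would then fall on a late intermediate instead of a small early alcohol. Oxygen-rich benzaldehydes have low-lying π,π* triplets and are poor oxetane formers, hence the acetates, and the aryl bromide and aryl vinyl ether are themselves light-sensitive.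
- Comparison: both plans make C7–C8 by collapse of a radical pair, but the chosen plan inherits C8 from a resolved acetal whereas this one creates it without control. Alternative 1 is more direct for the skeleton and weaker on stereochemistry.

**Alternative 2:** The aryl ether bond Ca–O7 of benzodioxane A4 is cut (Ca is the ring B carbon that carries O7), giving the open-chain threo bromo alcohol A5, in which O8–C8 and both stereocentres already exist.
- Forward key step: CuI, a phenanthroline ligand and Cs2CO3 join the C7 alkoxide to the ortho C–Br carbon (intramolecular Ullmann-type etherification, 6-exo).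
- In its favour: the reaction class is established for benzodioxanes. No bond to C7 or C8 is broken, so the threo arrangement of A5 should pass into the trans ring without any stereochemical assumption. Regiochemistry is fixed by which oxygen is attached first. On precedent, stereochemical security and regiocontrol this plan is better than the chosen one.
- Against it here: the burden moves to A5. Two adjacent stereocentres and a C8–O8 bond to a doubly ortho-substituted, weakly nucleophilic phenol must be built in a linear sequence, so the ring closure comes after about ten steps and the whole route would exceed eleven. The secondary benzylic alkoxide on an electron-rich ring is a reluctant partner and can suffer C7–C8 cleavage or hydrodebromination under hot carbonate. The carefully set C7 would in the end be equilibrated anyway once the ring A phenol is free.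
- Comparison: the ring and protecting-group pattern at the end are the same (equal). A two-electron C–O coupling at an sp2 carbon is mechanistically far safer than a carbene/ylide rearrangement. On step economy and convergence the chosen plan is ahead.

**Alternative 3:** The O8–C8 bond of benzodioxane aldehyde A6 is cut with inversion in mind, giving the anti (erythro) hydroxy ether A7. Its O7–C7 bond would come from Sharpless asymmetric epoxidation in the ring A cinnamyl series and opening of the epoxide at C7 by O7.
- Forward key step: PPh3 and diisopropyl azodicarboxylate turn the C8 hydroxyl into an oxyphosphonium group and the neighbouring phenol O8–H displaces it (6-exo-tet, inversion), converting the anti relationship of A7 into the trans ring.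
- In its favour: both stereocentres derive from one reliable catalytic asymmetric reaction and two stereospecific substitutions, so the stereochemical logic is explicit where the chosen plan relies on an untested retention (better). Ring B can carry its aldehyde from the start, so A6 sits at the oxidation level of 15 and the reduction/oxidation pair of the chosen plan is saved (better by two steps after ring formation). The Mitsunobu cyclisation is an established reaction type (better on precedent).
- Against it here: the ring B catechol must be differentiated so that the less acidic O7 opens the epoxide while the more acidic O8 waits, which costs protecting-group steps. Opening of an electron-rich aryl epoxide at the benzylic carbon can drift toward a cationic pathway and erode the anti relationship. In the Mitsunobu step the oxyphosphonium next to a benzylic aryloxy carbon can eliminate to an enol ether, and the nucleophile is a hindered phenol flanked by OMe and O7.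
- Comparison: overall length would be about the same as the chosen plan (equal), but linear and not convergent. Regiochemistry depends on protecting-group choreography, not on the bias of an acetal. The chosen plan concentrates its risk in one step; this one spreads moderate risk over three.

Key step: step 7

Assumption: the lipase is taken to acylate the (2S)-alcohol faster, so that the (2R)-alcohol 5 remains; with the opposite preference the (2R)-acetate would be isolated and methanolysed (K2CO3, MeOH) to the same 5 at the cost of one step.

Abbreviation: TBS = tert-butyldimethylsilyl; TBSO = tert-butyldimethylsilyloxy.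

## Route

Step 1  
Reactants: 1 methyl 3,4-dihydroxy-5-methoxybenzoate; 2 ethyl dibromoacetate  
Product: 3 2-ethyl 5-methyl 7-methoxy-1,3-benzodioxole-2,5-dicarboxylate (racemic at C2)  
Conditions: K2CO3, DMF, 70 °C  
Reagents that add atoms: none  
Why: Double O-alkylation of a catechol by a geminal dihalide (Williamson-type acetal formation); the first substitution gives an α-bromo-α-aryloxy ester that should close at once to the five-membered ring (5-exo-tet), and either phenol may react first because both end on the same carbon.

Step 2  
Reactants: 3 2-ethyl 5-methyl 7-methoxy-1,3-benzodioxole-2,5-dicarboxylate  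
Product: 4 methyl 2-(hydroxymethyl)-7-methoxy-1,3-benzodioxole-5-carboxylate (racemic)  
Conditions: NaBH4, MeOH/THF, 0 °C  
Reagents that add atoms: none  
Why: Chemoselective borohydride reduction: the ester flanked by two acetal oxygens is strongly activated, whereas the electron-rich aryl methyl ester should be inert at 0 °C; methanol as co-solvent keeps any transesterification of the aryl ester degenerate.

Step 3  
Reactants: 4 methyl 2-(hydroxymethyl)-7-methoxy-1,3-benzodioxole-5-carboxylate (racemic)  
Product: 5 methyl (2R)-2-(hydroxymethyl)-7-methoxy-1,3-benzodioxole-5-carboxylate (recovered unreacted enantiomer)  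
Conditions: Burkholderia cepacia lipase (immobilised), vinyl acetate, MTBE, 30 °C, stopped just past half conversion  
Reagents that add atoms: none  
Why: Lipase-catalysed kinetic resolution by irreversible transesterification of a primary alcohol whose stereocentre is the adjacent carbon; no stereocentre is created, the enzyme selects, and taking the slow enantiomer allows its enantiopurity to be raised by running beyond half conversion.

Step 4  
Reactants: 5 methyl (2R)-2-(hydroxymethyl)-7-methoxy-1,3-benzodioxole-5-carboxylate  
Product: 6 methyl (2R)-2-(TBSO-methyl)-7-methoxy-1,3-benzodioxole-5-carboxylate  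
Conditions: TBSCl, imidazole, CH2Cl2, rt  
Reagents that add atoms: tert-butyldimethylsilyl chloride, CC(C)(C)[Si](C)(C)Cl  
Why: Standard silylation of a primary alcohol; the O–H bond would otherwise insert the carbene in step 7, and the acetal stereocentre is not involved.

Step 5  
Reactants: 7 5-hydroxyvanillin (3,4-dihydroxy-5-methoxybenzaldehyde)  
Product: 8 3,4-bis(TBSO)-5-methoxybenzaldehyde  
Conditions: TBSCl, imidazole, DMF, rt  
Reagents that add atoms: tert-butyldimethylsilyl chloride, CC(C)(C)[Si](C)(C)Cl  
Why: Standard bis-silylation of a catechol; aryl silyl ethers are chosen because their oxygens are hindered and weakly basic and so should not compete for the carbene, unlike alkoxymethyl acetals.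

Step 6  
Reactants: 8 3,4-bis(TBSO)-5-methoxybenzaldehyde; 9 p-toluenesulfonyl hydrazide  
Product: 10 N'-[(E)-(3,4-bis(TBSO)-5-methoxyphenyl)methylidene]-4-methylbenzenesulfonohydrazide (tosylhydrazone of 8)  
Conditions: MeOH, rt  
Reagents that add atoms: none  
Why: Condensation of an aldehyde with a sulfonyl hydrazide to the N-tosylhydrazone, which should form under neutral conditions that leave aryl silyl ethers intact.

Step 7  
Reactants: 6 methyl (2R)-2-(TBSO-methyl)-7-methoxy-1,3-benzodioxole-5-carboxylate; 10 tosylhydrazone of 8  
Product: 13 methyl (2R,3R)-3-[3,4-bis(TBSO)-5-methoxyphenyl]-2-(TBSO-methyl)-8-methoxy-2,3-dihydro-1,4-benzodioxine-6-carboxylate (trans; C3 is lignan C7, C2 is lignan C8), via tosylhydrazone sodium salt 11 (not isolated), via aryldiazomethane 12 (not isolated)  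
Conditions: 10 (2.5 equiv), NaH, PhCF3, rt; suspension added in portions to 6, Rh2(O2CC7H15)4 (2 mol%), BnEt3NCl (10 mol%), PhCF3, 40 °C  
Reagents that add atoms: none  
Why: Proposed new method: thermal loss of sulfinate from salt 11 (Bamford–Stevens) should feed aryldiazomethane 12 slowly to the dirhodium carboxylate, the electrophilic aryl carbenoid should be captured by a lone pair of acetal oxygen O7 of 6 to give an oxonium ylide, and O7–C8 cleavage then leaves a C8 centre stabilised by O8 (radical or oxocarbenium character) still tethered through ring B to the O7-bound benzylic C7 centre, whose collapse forms C7–C8, a [1,2]-Stevens shift; the closest known reaction type is the rhodium- or copper-carbene ring expansion of 2-substituted 1,3-dioxolanes and of oxetanes with diazo compounds through oxonium ylides, which has not been shown for aryl-bound acetal oxygens or donor-only aryl carbenes. The dioxane closes by ring expansion from five to six members, O7–C7 coming from ylide formation and C7–C8 from recombination of the tethered 1,6-pair. C8 is not new: it should keep its configuration (retention) because the pair is held by the O8–aryl–O7 tether and is expected to collapse on the face O7 has just left before rotation about O8–C8, so the resolved (R)-acetal becomes (8R). The new stereocentre C7 is set under substrate control in the recombination, with aryl expected anti to the silyloxymethyl group, and any cis epimer is corrected in step 11. The step needs O7 over O8, secured by the methoxy group flanking O8 and by the para ester that lowers the basicity of O8; ylide formation over carbene dimerisation, secured by portionwise release of 12 and excess 10; and the acetal oxygen over all other oxygens, secured by hindered silyl ethers on ring A and C9 and by an ether-free, electron-poor solvent, while the ester-deactivated ring B and silyl-shielded ring A should disfavour arene cyclopropanation.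

Step 8  
Reactants: 13 methyl (2R,3R)-3-[3,4-bis(TBSO)-5-methoxyphenyl]-2-(TBSO-methyl)-8-methoxy-2,3-dihydro-1,4-benzodioxine-6-carboxylate  
Product: 14 {(2R,3R)-3-[3,4-bis(TBSO)-5-methoxyphenyl]-2-(TBSO-methyl)-8-methoxy-2,3-dihydro-1,4-benzodioxin-6-yl}methanol  
Conditions: iBu2AlH (DIBAL-H), CH2Cl2, −78 to 0 °C; aq. potassium sodium tartrate  
Reagents that add atoms: none  
Why: Aluminium hydride reduction of an aryl ester to the benzylic alcohol; silyl ethers and the dioxane are inert and no stereocentre is touched.

Step 9  
Reactants: 14 {(2R,3R)-3-[3,4-bis(TBSO)-5-methoxyphenyl]-2-(TBSO-methyl)-8-methoxy-2,3-dihydro-1,4-benzodioxin-6-yl}methanol  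
Product: 15 (2R,3R)-3-[3,4-bis(TBSO)-5-methoxyphenyl]-2-(TBSO-methyl)-8-methoxy-2,3-dihydro-1,4-benzodioxine-6-carbaldehyde  
Conditions: MnO2, CH2Cl2, rt  
Reagents that add atoms: none  
Why: Selective MnO2 oxidation of a benzylic alcohol to the aldehyde under neutral conditions without over-oxidation.

Step 10  
Reactants: 15 (2R,3R)-3-[3,4-bis(TBSO)-5-methoxyphenyl]-2-(TBSO-methyl)-8-methoxy-2,3-dihydro-1,4-benzodioxine-6-carbaldehyde  
Product: 16 (2E)-3-{(2R,3R)-3-[3,4-bis(TBSO)-5-methoxyphenyl]-2-(TBSO-methyl)-8-methoxy-2,3-dihydro-1,4-benzodioxin-6-yl}prop-2-enal  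
Conditions: Ph3P=CHCHO (1.3 equiv), toluene, 80 °C  
Reagents that add atoms: (triphenylphosphoranylidene)acetaldehyde, O=CC=P(c1ccccc1)(c1ccccc1)c1ccccc1  
Why: Wittig olefination with a stabilised formyl ylide, which should give the (E)-enal directly; the product enal is less electrophilic than 15, which together with the limited excess of ylide should hold the reaction at one homologation.

Step 11  
Reactants: 16 (2E)-3-{(2R,3R)-3-[3,4-bis(TBSO)-5-methoxyphenyl]-2-(TBSO-methyl)-8-methoxy-2,3-dihydro-1,4-benzodioxin-6-yl}prop-2-enal  
Product: 17 (2E)-3-[(2R,3R)-3-(3,4-dihydroxy-5-methoxyphenyl)-2-(hydroxymethyl)-8-methoxy-2,3-dihydro-1,4-benzodioxin-6-yl]prop-2-enal (target, CNP0103768.1)  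
Conditions: HF·pyridine, THF, 0 °C to rt; then CF3CO2H (cat.), MeCN, rt, under argon  
Reagents that add atoms: none  
Why: Fluoride-mediated desilylation of the two aryl and one alkyl silyl ethers under mildly acidic conditions that avoid phenoxides, followed by acid-catalysed equilibration of the para-hydroxybenzyl aryl ether: reversible C7–O7 ionisation to the ring A-stabilised cation and re-closure by O7 should bring any cis material to the thermodynamically preferred trans (7R) arrangement while C8 is not involved.

## Compound list

```
1 | methyl 3,4-dihydroxy-5-methoxybenzoate | COC(=O)c1cc(O)c(O)c(OC)c1 | starting material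
2 | ethyl dibromoacetate | CCOC(=O)C(Br)Br | starting material
3 | 2-ethyl 5-methyl 7-methoxy-1,3-benzodioxole-2,5-dicarboxylate (racemic) | CCOC(=O)C1Oc2cc(C(=O)OC)cc(OC)c2O1 | intermediate
4 | methyl 2-(hydroxymethyl)-7-methoxy-1,3-benzodioxole-5-carboxylate (racemic) | COC(=O)c1cc(OC)c2OC(CO)Oc2c1 | intermediate
5 | methyl (2R)-2-(hydroxymethyl)-7-methoxy-1,3-benzodioxole-5-carboxylate | COC(=O)c1cc(OC)c2O[C@H](CO)Oc2c1 | intermediate
6 | methyl (2R)-2-(TBSO-methyl)-7-methoxy-1,3-benzodioxole-5-carboxylate | COC(=O)c1cc(OC)c2O[C@H](CO[Si](C)(C)C(C)(C)C)Oc2c1 | intermediate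
7 | 5-hydroxyvanillin (3,4-dihydroxy-5-methoxybenzaldehyde) | COc1cc(C=O)cc(O)c1O | starting material
8 | 3,4-bis(TBSO)-5-methoxybenzaldehyde | COc1cc(C=O)cc(O[Si](C)(C)C(C)(C)C)c1O[Si](C)(C)C(C)(C)C | intermediate
9 | p-toluenesulfonyl hydrazide | Cc1ccc(cc1)S(=O)(=O)NN | starting material
10 | N'-[(E)-(3,4-bis(TBSO)-5-methoxyphenyl)methylidene]-4-methylbenzenesulfonohydrazide | COc1cc(/C=N/NS(=O)(=O)c2ccc(C)cc2)cc(O[Si](C)(C)C(C)(C)C)c1O[Si](C)(C)C(C)(C)C | intermediate
11 | sodium salt of tosylhydrazone 10 | COc1cc(/C=N/[N-]S(=O)(=O)c2ccc(C)cc2)cc(O[Si](C)(C)C(C)(C)C)c1O[Si](C)(C)C(C)(C)C.[Na+] | intermediate (not isolated)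
12 | 5-(diazomethyl)-1,2-bis(TBSO)-3-methoxybenzene | COc1cc(C=[N+]=[N-])cc(O[Si](C)(C)C(C)(C)C)c1O[Si](C)(C)C(C)(C)C | intermediate (not isolated)
13 | methyl (2R,3R)-3-[3,4-bis(TBSO)-5-methoxyphenyl]-2-(TBSO-methyl)-8-methoxy-2,3-dihydro-1,4-benzodioxine-6-carboxylate | CC(C)(C)[Si](C)(C)Oc1cc([C@H]2Oc3cc(C(=O)OC)cc(OC)c3O[C@@H]2CO[Si](C)(C)C(C)(C)C)cc(OC)c1O[Si](C)(C)C(C)(C)C | intermediate
14 | {(2R,3R)-3-[3,4-bis(TBSO)-5-methoxyphenyl]-2-(TBSO-methyl)-8-methoxy-2,3-dihydro-1,4-benzodioxin-6-yl}methanol | CC(C)(C)[Si](C)(C)Oc1cc([C@H]2Oc3cc(CO)cc(OC)c3O[C@@H]2CO[Si](C)(C)C(C)(C)C)cc(OC)c1O[Si](C)(C)C(C)(C)C | intermediate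
15 | (2R,3R)-3-[3,4-bis(TBSO)-5-methoxyphenyl]-2-(TBSO-methyl)-8-methoxy-2,3-dihydro-1,4-benzodioxine-6-carbaldehyde | CC(C)(C)[Si](C)(C)Oc1cc([C@H]2Oc3cc(C=O)cc(OC)c3O[C@@H]2CO[Si](C)(C)C(C)(C)C)cc(OC)c1O[Si](C)(C)C(C)(C)C | intermediate
16 | (2E)-3-{(2R,3R)-3-[3,4-bis(TBSO)-5-methoxyphenyl]-2-(TBSO-methyl)-8-methoxy-2,3-dihydro-1,4-benzodioxin-6-yl}prop-2-enal | CC(C)(C)[Si](C)(C)Oc1cc([C@H]2Oc3cc(/C=C/C=O)cc(OC)c3O[C@@H]2CO[Si](C)(C)C(C)(C)C)cc(OC)c1O[Si](C)(C)C(C)(C)C | intermediate
17 | (2E)-3-[(2R,3R)-3-(3,4-dihydroxy-5-methoxyphenyl)-2-(hydroxymethyl)-8-methoxy-2,3-dihydro-1,4-benzodioxin-6-yl]prop-2-enal | COc1cc([C@H]2Oc3cc(/C=C/C=O)cc(OC)c3O[C@@H]2CO)cc(O)c1O | target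
```

## Step count and least certain steps

Total step count: 11. Longest linear sequence: 9 steps (steps 1–4 and 7–11, from 1 to 17); the ring A branch (steps 5 and 6) joins at step 7.

**Step 7 (key step).**
- Most likely failure: the carbenoid does not engage the weakly basic aryl acetal oxygen and is lost to dimerisation (stilbene, azine) or arene addition. A donor-only aryl carbene is a modest electrophile, and O7 is an aryl-conjugated oxygen on an ester-bearing ring.
- Second failure mode: ylide formation at O8, which would give the regioisomeric dioxane.
- Third failure mode: erosion of configuration at C8, if the tethered radical or ion pair rotates about O8–C8 before it collapses.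
- Fallback (known chemistry, from 1 and 8, returning at 13):
  - 1 would be alkylated at its more acidic 4-hydroxyl (the future O8) with (4S)-4-benzyl-3-(bromoacetyl)-1,3-oxazolidin-2-one (Li2CO3, DMF) to give methyl 4-{2-[(4S)-4-benzyl-2-oxo-1,3-oxazolidin-3-yl]-2-oxoethoxy}-3-hydroxy-5-methoxybenzoate F1.
  - The remaining phenol (future O7) would be masked with allyl bromide and K2CO3 to give the allyl ether F2.
  - An Evans boron aldol reaction of F2 (Bu2BOTf, iPr2NEt, CH2Cl2, −78 °C) with 8 should give the syn aldol adduct F3, in which the auxiliary fixes C8.
  - LiBH4 (THF/MeOH, 0 °C) would cleave the auxiliary reductively to the (1R,2R)-1,3-diol F4, and Pd(PPh3)4 with morpholine would remove the allyl group to give the phenol diol F5.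
  - Catalytic camphorsulfonic acid in CH2Cl2 should close the dioxane through the ring A-stabilised C7 cation to the trans benzodioxane alcohol F6, with C7 under thermodynamic control and C8 untouched.
  - Silylation of the C9 hydroxyl (TBSCl, imidazole) gives 13.
  - Seven operations would replace one, but each is an established reaction type.

**Step 3.**
- Most likely failure: insufficient enantiodiscrimination by the lipase. The acetal carbon is stereogenic only through the remote methoxy and ester groups of ring B, so the two enantiomers present nearly the same shape at the carbinol.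
- Fallback (from 4, returning at 5): racemic 4 would be separated into its enantiomers by preparative supercritical-fluid chromatography on an immobilised polysaccharide carbamate phase, the (2R)-enantiomer being 5. This makes no new compound (entry F0). The absolute configuration would be assigned by X-ray analysis of a 4-bromobenzoate.

**Step 11.**
- Most likely failure: degradation during the acid stage. Loss of the C8 proton from the benzylic cation to an enol ether would destroy C8, external nucleophiles could trap the cation, and the enal and catechol are sensitive to prolonged acid. Incomplete cleavage of the hindered aryl silyl ethers is also possible.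
- Fallback (from 15, returning at 17): desilylation and acid equilibration would be done on the sturdier aldehyde 15 (HF·pyridine, THF; then catalytic CF3CO2H) to give (2R,3R)-3-(3,4-dihydroxy-5-methoxyphenyl)-2-(hydroxymethyl)-8-methoxy-2,3-dihydro-1,4-benzodioxine-6-carbaldehyde F7. The enal would then be installed last, by Wittig reaction of unprotected F7 with excess Ph3P=CHCHO in THF at 60 °C, giving 17. The stabilised ylide should tolerate free phenols, and the enal never meets the deprotection conditions.

**Step 10.**
- Most likely failure: over-homologation, a second Wittig reaction on the product enal to a dienal, or sluggish reaction of the electron-rich aldehyde that tempts a large excess of ylide.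
- Fallback (from 15, returning at 16): Horner–Wadsworth–Emmons reaction with triethyl phosphonoacetate (LiCl, DBU, MeCN) would give ethyl (2E)-3-{(2R,3R)-3-[3,4-bis(TBSO)-5-methoxyphenyl]-2-(TBSO-methyl)-8-methoxy-2,3-dihydro-1,4-benzodioxin-6-yl}prop-2-enoate F8. Reduction with iBu2AlH at −78 °C would give the allylic alcohol (2E)-3-{(2R,3R)-3-[3,4-bis(TBSO)-5-methoxyphenyl]-2-(TBSO-methyl)-8-methoxy-2,3-dihydro-1,4-benzodioxin-6-yl}prop-2-en-1-ol F9, and MnO2 would oxidise it to 16. This costs two more steps and cannot over-homologate.

## Further compounds

```
F1 | step 7 | methyl 4-{2-[(4S)-4-benzyl-2-oxo-1,3-oxazolidin-3-yl]-2-oxoethoxy}-3-hydroxy-5-methoxybenzoate | COC(=O)c1cc(O)c(OCC(=O)N2[C@@H](Cc3ccccc3)COC2=O)c(OC)c1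
F2 | step 7 | methyl 3-(allyloxy)-4-{2-[(4S)-4-benzyl-2-oxo-1,3-oxazolidin-3-yl]-2-oxoethoxy}-5-methoxybenzoate | COC(=O)c1cc(OCC=C)c(OCC(=O)N2[C@@H](Cc3ccccc3)COC2=O)c(OC)c1
F3 | step 7 | methyl 3-(allyloxy)-4-{[(2S,3R)-1-[(4S)-4-benzyl-2-oxo-1,3-oxazolidin-3-yl]-3-[3,4-bis(TBSO)-5-methoxyphenyl]-3-hydroxy-1-oxopropan-2-yl]oxy}-5-methoxybenzoate | CC(C)(C)[Si](C)(C)Oc1cc([C@@H](O)[C@@H](C(=O)N2[C@@H](Cc3ccccc3)COC2=O)Oc2c(OCC=C)cc(C(=O)OC)cc2OC)cc(OC)c1O[Si](C)(C)C(C)(C)C
F4 | step 7 | methyl 3-(allyloxy)-4-{[(1R,2R)-1-[3,4-bis(TBSO)-5-methoxyphenyl]-1,3-dihydroxypropan-2-yl]oxy}-5-methoxybenzoate | CC(C)(C)[Si](C)(C)Oc1cc([C@@H](O)[C@@H](CO)Oc2c(OCC=C)cc(C(=O)OC)cc2OC)cc(OC)c1O[Si](C)(C)C(C)(C)C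
F5 | step 7 | methyl 4-{[(1R,2R)-1-[3,4-bis(TBSO)-5-methoxyphenyl]-1,3-dihydroxypropan-2-yl]oxy}-3-hydroxy-5-methoxybenzoate | CC(C)(C)[Si](C)(C)Oc1cc([C@@H](O)[C@@H](CO)Oc2c(O)cc(C(=O)OC)cc2OC)cc(OC)c1O[Si](C)(C)C(C)(C)C
F6 | step 7 | methyl (2R,3R)-3-[3,4-bis(TBSO)-5-methoxyphenyl]-2-(hydroxymethyl)-8-methoxy-2,3-dihydro-1,4-benzodioxine-6-carboxylate | CC(C)(C)[Si](C)(C)Oc1cc([C@H]2Oc3cc(C(=O)OC)cc(OC)c3O[C@@H]2CO)cc(OC)c1O[Si](C)(C)C(C)(C)C
F0 | step 3 | none | none
F7 | step 11 | (2R,3R)-3-(3,4-dihydroxy-5-methoxyphenyl)-2-(hydroxymethyl)-8-methoxy-2,3-dihydro-1,4-benzodioxine-6-carbaldehyde | COc1cc([C@H]2Oc3cc(C=O)cc(OC)c3O[C@@H]2CO)cc(O)c1O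
F8 | step 10 | ethyl (2E)-3-{(2R,3R)-3-[3,4-bis(TBSO)-5-methoxyphenyl]-2-(TBSO-methyl)-8-methoxy-2,3-dihydro-1,4-benzodioxin-6-yl}prop-2-enoate | CC(C)(C)[Si](C)(C)Oc1cc([C@H]2Oc3cc(/C=C/C(=O)OCC)cc(OC)c3O[C@@H]2CO[Si](C)(C)C(C)(C)C)cc(OC)c1O[Si](C)(C)C(C)(C)C
F9 | step 10 | (2E)-3-{(2R,3R)-3-[3,4-bis(TBSO)-5-methoxyphenyl]-2-(TBSO-methyl)-8-methoxy-2,3-dihydro-1,4-benzodioxin-6-yl}prop-2-en-1-ol | CC(C)(C)[Si](C)(C)Oc1cc([C@H]2Oc3cc(/C=C/CO)cc(OC)c3O[C@@H]2CO[Si](C)(C)C(C)(C)C)cc(OC)c1O[Si](C)(C)C(C)(C)C
A1 | alternative 1 | 2-(3,4-diacetoxy-5-methoxyphenyl)-3-[4-bromo-2-methoxy-6-(methoxymethoxy)phenoxy]oxetane, C8 as in the target, C7 either | COc1cc(C2OC[C@H]2Oc2c(OC)cc(Br)cc2OCOC)cc(OC(C)=O)c1OC(C)=O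
A2 | alternative 1 | 3,4-diacetoxy-5-methoxybenzaldehyde | COc1cc(C=O)cc(OC(C)=O)c1OC(C)=O
A3 | alternative 1 | 5-bromo-2-(ethenyloxy)-1-methoxy-3-(methoxymethoxy)benzene | C=COc1c(OC)cc(Br)cc1OCOC
A4 | alternative 2 | tert-butyl({(2R,3R)-3-[3-methoxy-4,5-bis(methoxymethoxy)phenyl]-2-(TBSO-methyl)-8-methoxy-2,3-dihydro-1,4-benzodioxin-6-yl}methoxy)dimethylsilane | COCOc1cc([C@H]2Oc3cc(CO[Si](C)(C)C(C)(C)C)cc(OC)c3O[C@@H]2CO[Si](C)(C)C(C)(C)C)cc(OC)c1OCOC
A5 | alternative 2 | (1R,2R)-2-[2-bromo-4-(TBSO-methyl)-6-methoxyphenoxy]-3-(TBSO)-1-[3-methoxy-4,5-bis(methoxymethoxy)phenyl]propan-1-ol | COCOc1cc([C@@H](O)[C@@H](CO[Si](C)(C)C(C)(C)C)Oc2c(Br)cc(CO[Si](C)(C)C(C)(C)C)cc2OC)cc(OC)c1OCOC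
A6 | alternative 3 | (2R,3R)-3-[3-methoxy-4,5-bis(methoxymethoxy)phenyl]-2-(TBSO-methyl)-8-methoxy-2,3-dihydro-1,4-benzodioxine-6-carbaldehyde | COCOc1cc([C@H]2Oc3cc(C=O)cc(OC)c3O[C@@H]2CO[Si](C)(C)C(C)(C)C)cc(OC)c1OCOC
A7 | alternative 3 | 3-{[(1R,2S)-3-(TBSO)-2-hydroxy-1-[3-methoxy-4,5-bis(methoxymethoxy)phenyl]propyl]oxy}-4-hydroxy-5-methoxybenzaldehyde | COCOc1cc([C@@H](Oc2cc(C=O)cc(OC)c2O)[C@@H](O)CO[Si](C)(C)C(C)(C)C)cc(OC)c1OCOC
```
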